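**Retrosynthetic overview**

- Numbering follows ent-kaurane: C6 is the aldehyde carbon on C5, C7 the lactone carbonyl, C20 the lactone OCH2 on spiro C10, C15 the ketone, C16=C17 the exocyclic alkene. The plan rests on ring A (C1–C5 plus spiro C10): its trans C3-hydroxy/C4-acetoxy pair is a masked C3=C4 alkene, so ring A is a cyclohexene and a Diels–Alder retron with quaternary C10 as the dienophile carbon.
- Target ⇐ C6 alcohol oxidation ⇐ acetolysis of the 3,4-epoxide ⇐ C3=C4 tetracycle 18; ring D by C16–C13 radical closure from the C8 acetyl group, then α-methylenation; ring C by butadiene cycloaddition to C8=C9; lactone ring B by Knoevenagel closure of a C20 acetoacetate onto the C9 aldehyde.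
- Ring A by a catalytic enantioselective Diels–Alder reaction of dienyl silyl ether 3 (C2–C6) with acrolein 6 (C1, C10, C9, C20), forming C1–C2 and C5–C10.
- Order of ring formation: A, then B (lactone), then C, then D.

Key step: step 5

Assumption: the (S)-configured catalyst is taken to deliver the diene to the enal face described in step 5 (formyl C–H···O binding model for 2-substituted acroleins); should the sense prove opposite, the (R)-catalyst would be used with no other change.

**Route**

Step 1
Reactants: 1 (2E)-3-methylpent-2-en-4-yn-1-ol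
Product: 2 tert-butyl{[(2E)-3-methylpent-2-en-4-yn-1-yl]oxy}diphenylsilane
Conditions: TBDPSCl, imidazole, CH2Cl2, 0 °C to rt
Reagents that add atoms: tert-butyl(chloro)diphenylsilane CC(C)(C)[Si](Cl)(c1ccccc1)c1ccccc1
Why: Imidazole-promoted O-silylation of the primary allylic alcohol (substitution at silicon) gives a non-volatile enyne, and the tert-butyldiphenylsilyl group is chosen because it has to outlast Lewis acids, DDQ, tin hydride, peracid and acetic acid before its removal in step 16.

Step 2
Reactants: 2 tert-butyl{[(2E)-3-methylpent-2-en-4-yn-1-yl]oxy}diphenylsilane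
Product: 3 tert-butyl{[(2E)-3-methylpenta-2,4-dien-1-yl]oxy}diphenylsilane (diene, C2–C6)
Conditions: H2 (1 atm), Pd/CaCO3 poisoned with Pb(OAc)2, quinoline, hexane/EtOAc, rt
Reagents that add atoms: none
Why: Lindlar semi-hydrogenation adds one equivalent of H2 syn to the terminal alkyne on the lead-poisoned palladium surface and should stop at the vinyl group, leaving the (E)-trisubstituted alkene and its geometry untouched.

Step 3
Reactants: 4 2-methylidenepropane-1,3-diol
Product: 5 2-{[(4-methoxyphenyl)methoxy]methyl}prop-2-en-1-ol
Conditions: 4 (3 equiv), NaH (1 equiv), PMBCl (1 equiv), Bu4NI (cat.), THF/DMF, 0 °C to rt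
Reagents that add atoms: 4-methoxybenzyl chloride COc1ccc(CCl)cc1
Why: Williamson etherification of the monoalkoxide, in which the excess of the symmetrical diol suppresses dialkylation and the unreacted diol is removed by aqueous washing.

Step 4
Reactants: 5 2-{[(4-methoxyphenyl)methoxy]methyl}prop-2-en-1-ol
Product: 6 2-{[(4-methoxyphenyl)methoxy]methyl}prop-2-enal (dienophile; C1, C10, C9, C20)
Conditions: MnO2 (10 equiv), CH2Cl2, rt
Reagents that add atoms: none
Why: MnO2 oxidises the allylic alcohol selectively to the enal (heterogeneous allylic oxidation) without touching the benzylic ether, and the enal is used fresh because 2-substituted acroleins dimerise on standing.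

Step 5
Reactants: 3 tert-butyl{[(2E)-3-methylpenta-2,4-dien-1-yl]oxy}diphenylsilane; 6 2-{[(4-methoxyphenyl)methoxy]methyl}prop-2-enal
Product: 7 (1S,2R)-2-{[tert-butyl(diphenyl)silyl]oxymethyl}-1-{[(4-methoxyphenyl)methoxy]methyl}-3-methylcyclohex-3-ene-1-carbaldehyde (ring A; CHO = C20, cis to the C6 arm; CH2OPMB = C9)
Conditions: (S)-3,3-diphenyl-1-(2-methylphenyl)tetrahydro-1H,3H-pyrrolo[1,2-c][1,3,2]oxazaborole (20 mol%), HNTf2 (17 mol%), CH2Cl2, −78 °C
Reagents that add atoms: none
Why: The N-protonated oxazaborolidine binds the formyl oxygen of 6 at boron (formyl C–H···O contact to the ring oxygen, s-trans enal) and diene 3 adds in a concerted but asynchronous [4+2] cycloaddition in which the C1–C2 bond runs ahead of the C5–C10 bond; the closest known reaction type is the oxazaborolidinium-catalysed Diels–Alder reaction of 2-substituted acroleins with 1-substituted acyclic dienes. Ring A is closed in an intermolecular suprafacial–suprafacial [4+2] mode that forms both σ-bonds (C1–C2 and C5–C10) in one step and leaves the C3=C4 alkene. C10 is set by the catalyst, whose phenyl group cis to the bound aldehyde covers one face of the enal so that the diene should add to the face on which CHO, CH2OPMB and =CH2 run anticlockwise, and C5 is set relative to C10 by the (E)-geometry of the C4=C5 bond together with the endo position of the boron-bound formyl group, which places C20 cis to the C6 arm. Three selectivities are needed: regioselectivity (C10 to C5, not to C2) should come from the terminal silyloxymethyl substituent, which as in 1-vinylcycloalkenes outweighs the internal 2-methyl group and lets the unhindered C2 terminus bond first to the β-carbon C1; endo selectivity from the coordinated formyl group; enantioface selectivity from the catalyst. The bulky, weakly basic silyl ether should keep the dienyl C–O bond from ionising at −78 °C, and because the endo adduct puts the formyl carbon cis to C6, the formyl arm becomes C20 and the ether arm C9.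

Step 6
Reactants: 7 ring A aldehyde
Product: 8 ring A alcohol (7 with the formyl group reduced to the C20 CH2OH)
Conditions: NaBH4, MeOH/THF, 0 °C
Reagents that add atoms: none
Why: Borohydride reduction of the hindered, non-conjugated aldehyde turns C20 into the carbinol that becomes the lactone OCH2, and no stereocentre is touched.

Step 7
Reactants: 8 ring A alcohol
Product: 9 C20 acetoacetate (3-oxobutanoate ester of 8)
Conditions: 2,2,6-trimethyl-4H-1,3-dioxin-4-one, toluene, 110 °C
Reagents that add atoms: 2,2,6-trimethyl-4H-1,3-dioxin-4-one CC1=CC(=O)OC(C)(C)O1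
Why: Thermal retro-[4+2] fragmentation of the dioxinone releases acetylketene, which acylates even the neopentyl C20 alcohol under neutral conditions (acetoacetylation) so that neither ether nor the alkene is disturbed.

Step 8
Reactants: 9 C20 acetoacetate
Product: 10 C9 alcohol (9 without the 4-methoxybenzyl group)
Conditions: DDQ, CH2Cl2/pH 7 buffer, 0 °C
Reagents that add atoms: none
Why: Single-electron oxidation of the electron-rich benzyl ether by DDQ and hydrolysis of the resulting oxocarbenium ion frees the C9 alcohol under buffered, near-neutral conditions that spare the silyl ether and should keep the acetoacetyl group from migrating between the two C10 arms.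

Step 9
Reactants: 10 C9 alcohol
Product: 12 4-acetyl-7-{[tert-butyl(diphenyl)silyl]oxymethyl}-8-methyl-2-oxaspiro[5.5]undeca-4,8-dien-3-one (rings A and B; C8=C9; lactone OCH2 cis to the C6 arm), via keto ester aldehyde 11 (not isolated)
Conditions: Pr4N[RuO4] (5 mol%), N-methylmorpholine N-oxide, 4 Å MS, CH2Cl2, rt; filter; then piperidine (cat.), AcOH (cat.), CH2Cl2, rt
Reagents that add atoms: none
Why: Ley–Griffith oxidation gives the non-enolisable neopentyl aldehyde under neutral conditions, and amine-catalysed intramolecular Knoevenagel condensation with the tethered acetoacetate closes the six-membered lactone (ring B) with the C8=C9 bond necessarily endocyclic.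

Step 10
Reactants: 12 spiro lactone; 13 buta-1,3-diene
Product: 14 tricyclic keto lactone (cyclohexene ring C with C12=C13 cis-fused to the lactone; C8 acetyl cis to H-9; C9–C11 bond on the C1 side of ring A)
Conditions: 13 (10 equiv), ZnCl2 (1.0 equiv, 1 M in Et2O), CH2Cl2, −20 °C to rt, sealed tube
Reagents that add atoms: none
Why: Lewis-acid-promoted normal-demand Diels–Alder reaction of butadiene with the doubly activated alkylidene keto lactone, in which suprafacial addition fixes the cis relation of H-9 and the C8 acetyl group and the diene should approach the C8=C9 face flanked by C1H2 of ring A, not the face shielded by C5 with its silyloxymethyl arm, which sets C8 and C9 relative to C10.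

Step 11
Reactants: 14 tricyclic keto lactone
Product: 16 bromomethyl ketone (14 with C16 as CH2Br), via trimethylsilyl enol ether 15 (not isolated)
Conditions: LiN(SiMe3)2, TMSCl, THF, −78 °C; then NBS, THF, −78 to 0 °C
Reagents that add atoms: N-bromosuccinimide O=C1CCC(=O)N1Br; chlorotrimethylsilane C[Si](C)(C)Cl (atoms in 15 only)
Why: The ketone can enolise only toward its methyl group (C8 is quaternary and the lactone has no α-hydrogen), so kinetic silyl enol ether formation followed by electrophilic bromination with NBS at low temperature should give the bromomethyl ketone without attack on the two isolated alkenes.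

Step 12
Reactants: 16 bromomethyl ketone
Product: 17 tetracyclic keto lactone (bicyclo[3.2.1]octan-15-one rings C and D; C16 = CH2; C3=C4 intact)
Conditions: Bu3SnH (slow addition), AIBN (cat.), benzene (0.01 M), 80 °C
Reagents that add atoms: none
Why: Tin-hydride-mediated 5-exo-trig radical cyclisation in which the α-keto radical at C16, held axial on ring C by C8, adds to the near end C13 of the C12=C13 bond and the resulting C12 radical is reduced, the configuration at C13 following from C8 because the two-carbon bridge can span only one face.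

Step 13
Reactants: 17 tetracyclic keto lactone
Product: 18 exo-methylene enone (C16=C17)
Conditions: (CH2O)n, N-methylanilinium trifluoroacetate, THF, 65 °C
Reagents that add atoms: formaldehyde (as paraformaldehyde) C=O
Why: Mannich-type α-methylenation at C16, the only enolisable position of the C15 ketone, with loss of the amine in situ should give the exocyclic enone.

Step 14
Reactants: 18 exo-methylene enone
Product: 19 3,4-epoxide (epoxide oxygen anti to C20 and to the C6 arm)
Conditions: mCPBA (1.1 equiv), CH2Cl2, 0 °C
Reagents that add atoms: 3-chloroperoxybenzoic acid O=C(OO)c1cccc(Cl)c1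
Why: Prilezhaev epoxidation selects the electron-rich trisubstituted C3=C4 bond over the electron-poor enone, and the peracid should attack the face opposite the axial C20 methylene and the C6 silyloxymethyl arm so that the oxygen ends up anti to both.

Step 15
Reactants: 19 3,4-epoxide
Product: 20 hydroxy acetate silyl ether (C4 acetate syn to C20, C3 hydroxyl anti; trans-diaxial)
Conditions: glacial AcOH, 35 °C
Reagents that add atoms: acetic acid CC(=O)O
Why: Acid-assisted anti opening of the epoxide by acetic acid at the tertiary carbon C4 with inversion (Fürst–Plattner trans-diaxial opening), in which the electronic preference for the tertiary centre and the chair with C9 and C6 equatorial point to the same product, should give the C4 acetate and leave the C3 hydroxyl in place.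

Step 16
Reactants: 20 hydroxy acetate silyl ether
Product: 21 C3,C6-diol (primary C6 alcohol free)
Conditions: HF·pyridine, THF/pyridine, 0 °C to rt
Reagents that add atoms: none
Why: Fluoride cleaves the Si–O bond under weakly acidic conditions that should avoid acetyl migration, retro-Claisen opening of the β-keto lactone and conjugate addition to the enone.

Step 17
Reactants: 21 C3,C6-diol
Product: 22 CNP0199571.1 (target)
Conditions: TEMPO (cat.), PhI(OAc)2, CH2Cl2, rt
Reagents that add atoms: none
Why: Oxoammonium oxidation (TEMPO/PhI(OAc)2) is selective for the primary C6 alcohol over the hindered secondary C3 alcohol and stops at the aldehyde under non-basic conditions, so C5 should not epimerise and the β-acetoxy group should not be eliminated.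

**Compound list**

1 | (2E)-3-methylpent-2-en-4-yn-1-ol | C#C/C(C)=C/CO | starting material
2 | tert-butyl{[(2E)-3-methylpent-2-en-4-yn-1-yl]oxy}diphenylsilane | C#C/C(C)=C/CO[Si](c1ccccc1)(c1ccccc1)C(C)(C)C | intermediate
3 | tert-butyl{[(2E)-3-methylpenta-2,4-dien-1-yl]oxy}diphenylsilane | C=C/C(C)=C/CO[Si](c1ccccc1)(c1ccccc1)C(C)(C)C | intermediate
4 | 2-methylidenepropane-1,3-diol | C=C(CO)CO | starting material
5 | 2-{[(4-methoxyphenyl)methoxy]methyl}prop-2-en-1-ol | COc1ccc(COCC(=C)CO)cc1 | intermediate
6 | 2-{[(4-methoxyphenyl)methoxy]methyl}prop-2-enal | COc1ccc(COCC(=C)C=O)cc1 | intermediate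
7 | (1S,2R)-2-{[tert-butyl(diphenyl)silyl]oxymethyl}-1-{[(4-methoxyphenyl)methoxy]methyl}-3-methylcyclohex-3-ene-1-carbaldehyde | COc1ccc(COC[C@@]2(CCC=C(C)[C@H]2CO[Si](c3ccccc3)(c3ccccc3)C(C)(C)C)C=O)cc1 | intermediate
8 | ring A alcohol (C20 CH2OH; configuration at C5 and C10 as in 7) | COc1ccc(COC[C@@]2(CCC=C(C)[C@H]2CO[Si](c3ccccc3)(c3ccccc3)C(C)(C)C)CO)cc1 | intermediate
9 | C20 acetoacetate of 8 | COc1ccc(COC[C@@]2(CCC=C(C)[C@H]2CO[Si](c3ccccc3)(c3ccccc3)C(C)(C)C)COC(=O)CC(C)=O)cc1 | intermediate
10 | C9 alcohol (free CH2OH on C10 beside the C20 acetoacetate) | OC[C@@]1(CCC=C(C)[C@H]1CO[Si](c2ccccc2)(c2ccccc2)C(C)(C)C)COC(=O)CC(C)=O | intermediate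
11 | C9 aldehyde beside the C20 acetoacetate | O=C[C@@]1(CCC=C(C)[C@H]1CO[Si](c2ccccc2)(c2ccccc2)C(C)(C)C)COC(=O)CC(C)=O | intermediate (not isolated)
12 | 4-acetyl-7-{[tert-butyl(diphenyl)silyl]oxymethyl}-8-methyl-2-oxaspiro[5.5]undeca-4,8-dien-3-one (lactone OCH2 cis to the C6 arm) | CC(=O)C1=C[C@@]2(CCC=C(C)[C@H]2CO[Si](c3ccccc3)(c3ccccc3)C(C)(C)C)COC1=O | intermediate
13 | buta-1,3-diene | C=CC=C | starting material
14 | tricyclic keto lactone (ring C cyclohexene, C12=C13; C8 acetyl cis to H-9; C11 on the C1 side of ring A) | CC(=O)[C@]12CC=CC[C@H]1[C@@]1(CCC=C(C)[C@H]1CO[Si](c3ccccc3)(c3ccccc3)C(C)(C)C)COC2=O | intermediate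
15 | trimethylsilyl enol ether of 14 (C15=C16) | C=C(O[Si](C)(C)C)[C@]12CC=CC[C@H]1[C@@]1(CCC=C(C)[C@H]1CO[Si](c3ccccc3)(c3ccccc3)C(C)(C)C)COC2=O | intermediate (not isolated)
16 | bromomethyl ketone (C16 CH2Br) | BrCC(=O)[C@]12CC=CC[C@H]1[C@@]1(CCC=C(C)[C@H]1CO[Si](c3ccccc3)(c3ccccc3)C(C)(C)C)COC2=O | intermediate
17 | tetracyclic keto lactone (bicyclo[3.2.1]octan-15-one, C16 CH2) | C1C(=O)[C@]23C[C@H]1CC[C@H]2[C@@]1(CCC=C(C)[C@H]1CO[Si](c4ccccc4)(c4ccccc4)C(C)(C)C)COC3=O | intermediate
18 | exo-methylene enone (C16=C17, C3=C4 intact) | C=C1C(=O)[C@]23C[C@H]1CC[C@H]2[C@@]1(CCC=C(C)[C@H]1CO[Si](c4ccccc4)(c4ccccc4)C(C)(C)C)COC3=O | intermediate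
19 | 3,4-epoxide (oxygen anti to C20 and to the C6 arm) | C=C1C(=O)[C@]23C[C@H]1CC[C@H]2[C@@]1(CC[C@@H]4O[C@]4(C)[C@H]1CO[Si](c5ccccc5)(c5ccccc5)C(C)(C)C)COC3=O | intermediate
20 | C3-hydroxy C4-acetate, C6 silyl ether | C=C1C(=O)[C@]23C[C@H]1CC[C@H]2[C@@]1(CC[C@H](O)[C@@](C)(OC(C)=O)[C@H]1CO[Si](c4ccccc4)(c4ccccc4)C(C)(C)C)COC3=O | intermediate
21 | C3,C6-diol with C4 acetate | C=C1C(=O)[C@]23C[C@H]1CC[C@H]2[C@@]1(CC[C@H](O)[C@@](C)(OC(C)=O)[C@H]1CO)COC3=O | intermediate
22 | CNP0199571.1 | C=C1C(=O)[C@]23C[C@H]1CC[C@H]2[C@@]1(CC[C@H](O)[C@@](C)(OC(C)=O)[C@H]1C=O)COC3=O | target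

**Step count**

Total: 17 steps. Longest linear sequence: 15 steps (steps 1–2 then 5–17, or steps 3–4 then 5–17).

**Steps most likely to fail**

1. Step 5 (key cycloaddition). The two ether oxygens may tie up the boron cation, or the acid may ionise the dienyl C–O bond, so that turnover stops and an unselective background reaction takes over, with poor enantioface control and erosion of the ortho and endo preferences. Fallback, setting out from 3 and 6: the cycloaddition is run with an achiral promoter (Me2AlCl, CH2Cl2, −78 °C) to give the racemic endo adduct, that is 7 together with the enantiomer of 7 F1. Reduction with NaBH4 gives 8 together with the enantiomer of 8 F2, and the two are separated by preparative chromatography on a chiral stationary phase (cellulose tris(3,5-dimethylphenylcarbamate)). The route is re-entered at 8.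

2. Step 12 (ring D closure). The planar α-keto radical closes more slowly than an alkyl radical, so hydrogen transfer before cyclisation (returning 14) or attack at the far alkene carbon C12 (6-endo, bicyclo[2.2.2]octane skeleton) may compete. Fallback, setting out from 14: silyl enol ether 15 is isolated and treated with Pd(OAc)2 (1 equiv, MeCN, rt) in an oxidative cycloalkenylation. The palladium enolate, which has no β-hydrogen of its own, inserts the C13=C12 bond in the 5-exo mode, and syn β-hydride elimination toward C11 should give the C11=C12 bicyclo[3.2.1]octenone F3. Diimide (2-nitrobenzenesulfonyl hydrazide, Et3N, CH2Cl2, rt) then saturates the strained disubstituted alkene in preference to the trisubstituted C3=C4 bond and returns 17.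

3. Step 15 (acetolysis). With the weak nucleophile acetic acid, the activated epoxide may lose a proton to give an allylic alcohol or undergo a hydride shift to the C3 ketone, or the reaction may be too slow to compete with loss of the silyl ether. Fallback, setting out from 19: hydrolytic opening (HClO4 cat., THF/H2O, 0 °C) at the tertiary carbon gives the trans-diaxial 3,4-diol F4. Silylation of the secondary C3 hydroxyl only (TESCl, imidazole) gives the C3 triethylsilyl ether F5. Acetylation of the remaining tertiary C4 hydroxyl (Ac2O, 4-(dimethylamino)pyridine, Et3N, CH2Cl2, 40 °C) gives the C4 acetate F6. HF·pyridine then removes both silyl groups and the route is re-entered at 21.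

**Further compounds**

F1 | step 5 | enantiomer of 7, (1R,2S)-2-{[tert-butyl(diphenyl)silyl]oxymethyl}-1-{[(4-methoxyphenyl)methoxy]methyl}-3-methylcyclohex-3-ene-1-carbaldehyde | COc1ccc(COC[C@]2(CCC=C(C)[C@@H]2CO[Si](c3ccccc3)(c3ccccc3)C(C)(C)C)C=O)cc1
F2 | step 5 | enantiomer of 8 | COc1ccc(COC[C@]2(CCC=C(C)[C@@H]2CO[Si](c3ccccc3)(c3ccccc3)C(C)(C)C)CO)cc1
F3 | step 12 | C11=C12 bicyclo[3.2.1]octenone (17 with a C11=C12 double bond) | C1C(=O)[C@]23C[C@H]1C=C[C@H]2[C@@]1(CCC=C(C)[C@H]1CO[Si](c4ccccc4)(c4ccccc4)C(C)(C)C)COC3=O
F4 | step 15 | trans-3,4-diol (C4 hydroxyl syn to C20, C3 hydroxyl anti), C6 silyl ether | C=C1C(=O)[C@]23C[C@H]1CC[C@H]2[C@@]1(CC[C@H](O)[C@@](C)(O)[C@H]1CO[Si](c4ccccc4)(c4ccccc4)C(C)(C)C)COC3=O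
F5 | step 15 | C3 triethylsilyl ether of F4 | C=C1C(=O)[C@]23C[C@H]1CC[C@H]2[C@@]1(CC[C@H](O[Si](CC)(CC)CC)[C@@](C)(O)[C@H]1CO[Si](c4ccccc4)(c4ccccc4)C(C)(C)C)COC3=O
F6 | step 15 | C4 acetate of F5 | C=C1C(=O)[C@]23C[C@H]1CC[C@H]2[C@@]1(CC[C@H](O[Si](CC)(CC)CC)[C@@](C)(OC(C)=O)[C@H]1CO[Si](c4ccccc4)(c4ccccc4)C(C)(C)C)COC3=O
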